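Whatever happens in a closed flask, the shares of what was charged still add up to the whole, so I only need to know who holds what the substrate gives up.

- violet: substrate 24 mM; run made earlier
- flask: substrate 12 mM; time 20 min
violet run (percent of the substrate charged)

| time / s | intermediate B / % | substrate / % | intermediate A / % | product / % |
|---|---|---|---|---|
| 10.0 | 0.6 | 96.0 | 1.3 | 0.8 |
| 25.0 | 4.8 | 91.6 | 5.4 | 0 |
| 40.0 | 4.4 | 85.6 | 7.6 | 2.8 |
| 60.0 | 7.1 | 79.4 | 10.5 | 1.4 |
| 90.0 | 10.4 | 72.0 | 12.6 | 1.0 |
| 120 | 13.5 | 64.0 | 17.0 | 2.3 |

(standard deviation of a reading: 1 percentage point)
- the largest share of what was charged as substrate, at 20 min belongs to (intermediate A / product / substrate / intermediate B)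
- the largest share itself, whichever of these holds it, in percent of the substrate charged
- a reading or a percentage of product counts all its forms, free or not
- a reading or a percentage of substrate is of its free form alone

From the last violet reading I take the time I measure the flask by, the substrate half-life 3.11 min, defined as the time for substrate to halve if its fall stays first order. I assume it holds at the flask's smaller charge, so the flask's 20 min is 6.43 half-lives, leaving 1.15% substrate. Product at its early pace, itself a scattered reading, reaches 23.0%, which leaves 75.8% for the intermediates.

In the first extreme, kinetic control, both intermediates are ends and keep their last violet split: intermediate A 42.3%, intermediate B 33.6%. In the second, intermediate A is a store that hands everything on, and intermediate B takes the 75.8%. The flask lies between. Its time is longer than the half-life, so a return at that pace has had time, and I commit to intermediate B. The forecast says product at 58%, adding “The route is poorly determined”; there we part.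

The flask gives intermediate B at 48.8%, and left ten times as long it holds 73.5% of intermediate B with intermediate A at 0%. Substrate at 20 min stands at 15.3%, more than the 1.15% the half-life gives.

    substrate ⇌ intermediate A (K = 0.630, k = 0.130 min⁻¹)
    substrate → intermediate B (k = 0.0940 min⁻¹)
    substrate → product (k = 0.00660 min⁻¹)
    intermediate B ⇌ product (K = 0.360, k = 0.170 min⁻¹)
    substrate + product ⇌ idle adduct, settled at all times (K = 98.0 M⁻¹)

For a neighbour flask read at 50 min, the violet half-life taken at face value gives 16.1 halvings and an estimate of 0.00143% substrate. That neighbour computes to 3.48% substrate, more than the estimate, with intermediate B at 67.5% and intermediate A at 2.86%.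

The earlier runs and the new flask are calculated for an exercise; noise was put on by code.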